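The target is the meso 1,4-diketone C1–C4 in which C2 and C3 each carry a CH2 bonded to a 4-hydroxyphenyl ring (rings C, D). Each of these CH2 carbons is β to a carbonyl (C1=O, C4=O), a homoenolate position, so both CH2–aryl bonds are disconnected together. The precursor is a meso bicyclopropanediol: C1 and C4 are cyclopropanol carbinol carbons bearing the protected resorcinol rings A and B, and the future benzylic CH2 groups are the ring methylenes. One palladium-catalysed operation opens both rings, releases both ketones and attaches rings C and D without touching C2 or C3. Benzyl ethers are used throughout, so the last step is a neutral hydrogenolysis.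

Key step: step 6

Remark: the target's descriptors read (2R,3S) on identically substituted centres, which is the achiral meso form, so only relative configuration has to be controlled. Chiral intermediates are racemic and drawn as one enantiomer, and the chain numbering C1–C4 of the target is used for all compounds.

Step 1
Reactants: 1 2',4'-dihydroxyacetophenone
Product: 2 2',4'-bis(benzyloxy)acetophenone
Conditions: BnBr (2.5 equiv), K2CO3 (3 equiv), DMF, 70 °C
Reagents that add atoms: benzyl bromide, BrCc1ccccc1
Why: Williamson ether synthesis, in which carbonate in hot DMF deprotonates both phenols (the hydrogen-bonded 2'-OH included) and benzyl bromide is an unhindered SN2 partner, so full O-benzylation is expected and no stereocentre is involved.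

Step 2
Reactants: 2 2',4'-bis(benzyloxy)acetophenone (two molecules)
Product: 4 1,4-bis[2,4-bis(benzyloxy)phenyl]butane-1,4-dione, via lithium enolate 3 (not isolated)
Conditions: LiN(iPr)2 (1.1 equiv), THF, −78 °C; then CuCl2 (1.1 equiv), DMF, −78 °C to rt
Reagents that add atoms: none
Why: Oxidative homocoupling of a ketone enolate, in which CuCl2 takes one electron from each enolate 3 and the two α-carbons (future C2 and C3) join, a reaction type well established for aryl methyl ketones, which have one enolisable site and give an achiral 1,4-diketone.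

Step 3
Reactants: 4 1,4-bis[2,4-bis(benzyloxy)phenyl]butane-1,4-dione
Product: 5 (1Z,3Z)-1,4-bis[2,4-bis(benzyloxy)phenyl]-1,4-bis(trimethylsilyloxy)buta-1,3-diene
Conditions: Me3SiOTf (2.6 equiv), Et3N (4 equiv), CH2Cl2, 0 °C to rt; cold aq. NaHCO3 wash, used without chromatography
Reagents that add atoms: trimethylsilyl trifluoromethanesulfonate, C[Si](C)(C)OS(=O)(=O)C(F)(F)F
Why: Soft enolisation–silylation with a silyl triflate and a tertiary amine, in which each carbonyl can enolise only toward C2 or C3, the excess amine keeps the medium non-acidic so that Paal–Knorr closure to a furan is suppressed, and the Z geometry (OSiMe3 cis to the chain) is the one normally obtained from aryl alkyl ketones because the aryl group avoids the chain.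

Step 4
Reactants: 5 (1Z,3Z)-bis(silyl enol ether); 6 diiodomethane
Product: 8 meso-(1R,1'S,2R,2'S)-2,2'-bis[2,4-bis(benzyloxy)phenyl]-2,2'-bis(trimethylsilyloxy)-1,1'-bi(cyclopropane) (each OSiMe3 cis to the other ring; formed beside its dl diastereomer), via monocyclopropane 7 (not isolated)
Conditions: Et2Zn (4 equiv), 6 (8 equiv), DME (4 equiv), CH2Cl2, −15 to 0 °C; pyridine, then aq. NaHCO3 quench
Reagents that add atoms: none
Why: Simmons–Smith cyclopropanation (Furukawa variant), in which the zinc carbenoid adds suprafacially to each electron-rich enol ether so that the Z geometry places every OSiMe3 cis to the neighbouring ring, while the C2/C3 relationship is decided in the second transfer to 7, whose conformer locked by allylic 1,3-strain (C2–H eclipsing C3=C4) shows one face flanked by the ring CH2 (leading to the dl isomer) and one flanked by C1 and its OSiMe3 oxygen (leading to meso 8), so both isomers are expected and the small, still zinc-coordinating SiMe3 group is chosen to give the meso pathway its best chance.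

Step 5
Reactants: 8 meso-bis(trimethylsilyl ether) (as the mixture with its dl diastereomer)
Product: 9 meso-(1R,1'S,2R,2'S)-2,2'-bis[2,4-bis(benzyloxy)phenyl]-[1,1'-bi(cyclopropane)]-2,2'-diol (each OH cis to the other ring)
Conditions: Bu4NF/AcOH (1:1, 2.5 equiv), THF, 0 °C; diastereomers separated on Et3N-deactivated SiO2, then crystallisation; stored cold under argon
Reagents that add atoms: none
Why: Fluoride-induced Si–O cleavage, buffered with acetic acid so that neither base- nor acid-induced opening of the electron-rich 1-arylcyclopropanols sets in, touches no C–O or C–C bond, so all four stereocentres are retained and the non-enolisable diastereomers can be separated without interconversion.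

Step 6
Reactants: 9 meso-bicyclopropanediol; 10 1-(benzyloxy)-4-bromobenzene (two molecules)
Product: 12 meso-(2R,3S)-2,3-bis[4-(benzyloxy)benzyl]-1,4-bis[2,4-bis(benzyloxy)phenyl]butane-1,4-dione, via keto cyclopropanol 11 (not isolated)
Conditions: 10 (2.6 equiv), Pd(OAc)2 (10 mol %), XPhos (20 mol %), Cs2CO3 (3 equiv), degassed dry toluene, 70 °C
Reagents that add atoms: none
Why: Zerovalent palladium, formed from Pd(OAc)2 and XPhos, inserts into the C–Br bond of 10, carbonate-assisted exchange puts the arylpalladium unit on a cyclopropanol oxygen of 9, β-carbon elimination cuts the carbinol–CH2 bond, and the primary alkyl(aryl)palladium homoenolate collapses by C(sp3)–C(sp2) reductive elimination, first to 11 and, after the same cycle on the second ring, to 12. The closest known reaction type is the palladium-catalysed ring-opening cross-coupling of tertiary cyclopropanols, 1,2-disubstituted ones from silyl enol ethers included, with aryl bromides, here simply run at two sites of one molecule. No ring is closed and no stereocentre is created: the carbinol stereocentres dissolve into C1=O and C4=O, and since no bond to C2 or C3 is made or broken, meso 9 maps onto meso 12. The regioselectivity needed, cleavage toward CH2 and not toward C2 or C3, is secured by the substrate, because only the unsubstituted ring carbon gives an unhindered primary alkylpalladium. The chemoselectivity needed, reductive elimination ahead of β-hydride loss from C2–H or C3–H and ahead of protonation of the homoenolate, is served by the bulky electron-rich biarylphosphine, by chelation of palladium to the new carbonyl oxygen and by anhydrous conditions. A sparingly soluble carbonate in toluene at moderate temperature keeps enolisation of the hindered α-CH groups of 11 and 12, and thus epimerisation, slow.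

Step 7
Reactants: 12 meso-hexabenzyl ether
Product: 13 meso-(2R,3S)-1,4-bis(2,4-dihydroxyphenyl)-2,3-bis(4-hydroxybenzyl)butane-1,4-dione (target)
Conditions: H2 (1 atm), Pd/C (10 wt % Pd), THF–MeOH 1:1, rt, stopped when uptake ends
Reagents that add atoms: none
Why: Catalytic hydrogenolysis of six aryl benzyl ethers under neutral conditions offers no acid or base to epimerise C2/C3 or to dehydrate the 1,4-diketone to a furan (Paal–Knorr), while the electron-rich, hydrogen-bonded 2,4-dihydroxyphenyl ketones are reduced far more slowly than O–benzyl bonds are cleaved, as in the routine debenzylation of protected dihydrochalcones.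

Compound list
1 | 2',4'-dihydroxyacetophenone | CC(=O)c1ccc(O)cc1O | starting material
2 | 2',4'-bis(benzyloxy)acetophenone | CC(=O)c1ccc(OCc2ccccc2)cc1OCc1ccccc1 | intermediate
3 | lithium enolate of 2 | C=C(O[Li])c1ccc(OCc2ccccc2)cc1OCc1ccccc1 | intermediate
4 | 1,4-bis[2,4-bis(benzyloxy)phenyl]butane-1,4-dione | O=C(CCC(=O)c1ccc(OCc2ccccc2)cc1OCc1ccccc1)c1ccc(OCc2ccccc2)cc1OCc1ccccc1 | intermediate
5 | (1Z,3Z)-1,4-bis[2,4-bis(benzyloxy)phenyl]-1,4-bis(trimethylsilyloxy)buta-1,3-diene | C[Si](C)(C)O/C(=C\C=C(/O[Si](C)(C)C)c1ccc(OCc2ccccc2)cc1OCc1ccccc1)c1ccc(OCc2ccccc2)cc1OCc1ccccc1 | intermediate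
6 | diiodomethane | ICI | starting material
7 | racemic rel-(1R,2R)-1-aryl-1-(trimethylsilyloxy)-2-[(Z)-2-aryl-2-(trimethylsilyloxy)ethenyl]cyclopropane, aryl = 2,4-bis(benzyloxy)phenyl, OSiMe3 cis to the alkenyl group | C[Si](C)(C)O[C@]1(c2ccc(OCc3ccccc3)cc2OCc2ccccc2)C[C@@H]1/C=C(\O[Si](C)(C)C)c1ccc(OCc2ccccc2)cc1OCc1ccccc1 | intermediate
8 | meso-(1R,1'S,2R,2'S)-2,2'-bis[2,4-bis(benzyloxy)phenyl]-2,2'-bis(trimethylsilyloxy)-1,1'-bi(cyclopropane) | C[Si](C)(C)O[C@]1(c2ccc(OCc3ccccc3)cc2OCc2ccccc2)C[C@@H]1[C@@H]1C[C@@]1(O[Si](C)(C)C)c1ccc(OCc2ccccc2)cc1OCc1ccccc1 | intermediate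
9 | meso-(1R,1'S,2R,2'S)-2,2'-bis[2,4-bis(benzyloxy)phenyl]-[1,1'-bi(cyclopropane)]-2,2'-diol | O[C@]1(c2ccc(OCc3ccccc3)cc2OCc2ccccc2)C[C@@H]1[C@@H]1C[C@@]1(O)c1ccc(OCc2ccccc2)cc1OCc1ccccc1 | intermediate
10 | 1-(benzyloxy)-4-bromobenzene | Brc1ccc(OCc2ccccc2)cc1 | starting material
11 | racemic keto cyclopropanol: one ring of 9 opened and arylated (C2 R, C3 S, C4 S, relative), the other ring intact | O=C(c1ccc(OCc2ccccc2)cc1OCc1ccccc1)[C@H](Cc1ccc(OCc2ccccc2)cc1)[C@@H]1C[C@@]1(O)c1ccc(OCc2ccccc2)cc1OCc1ccccc1 | intermediate
12 | meso-(2R,3S)-2,3-bis[4-(benzyloxy)benzyl]-1,4-bis[2,4-bis(benzyloxy)phenyl]butane-1,4-dione | O=C(c1ccc(OCc2ccccc2)cc1OCc1ccccc1)[C@@H](Cc1ccc(OCc2ccccc2)cc1)[C@@H](Cc1ccc(OCc2ccccc2)cc1)C(=O)c1ccc(OCc2ccccc2)cc1OCc1ccccc1 | intermediate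
13 | meso-(2R,3S)-1,4-bis(2,4-dihydroxyphenyl)-2,3-bis(4-hydroxybenzyl)butane-1,4-dione | O=C(c1ccc(O)cc1O)[C@@H](Cc1ccc(O)cc1)[C@@H](Cc1ccc(O)cc1)C(=O)c1ccc(O)cc1O | target

Total step count: 7. Longest linear sequence: 7 (1 to 13; compounds 6 and 10 are bought).

Steps most likely to fail

**Step 6.**
- What may go wrong:
  - The alkylpalladium homoenolate may lose β-hydride from C2–H or C3–H faster than it couples.
  - The cyclopropanols may simply be protonated open.
  - The reaction may stall after the first ring because 11 rests as a cyclic hemiketal.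
  - The carbonate may epimerise C2/C3.
- Fallback: polar enolate alkylation, which forms the C2–CH2 and C3–CH2 bonds instead of the CH2–aryl bonds. It sets out from 4.
  - LiN(SiMe3)2 (1 equiv) in THF at −78 °C, followed by 4-(benzyloxy)benzyl bromide, should give the racemic monobenzylated diketone F1.
  - A second kinetic deprotonation should take the less hindered C3 methylene. The same bromide should then give 12 beside its dl isomer, from which 12 is taken by crystallisation.
  - The route is rejoined at 12.

**Step 4.**
- What may go wrong: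
  - Facial selectivity in the second CH2 transfer may run against the meso series, since the less hindered face of 7 leads to the dl series.
  - The zinc salts may open the siloxycyclopropanes.
- Which isomer is which is to be settled at the stage of 9, by X-ray diffraction or by chiral-phase HPLC, where only the dl isomer can split into two peaks.
- Fallback: thermodynamic correction after the coupling, in place of separation before it. It sets out from 5.
  - Cyclopropanation as in step 4 gives mainly the dl bis(silyl ether) F2.
  - Buffered fluoride gives the dl diol F3.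
  - Coupling with 10 under the conditions of step 6 gives the dl diketone F4.
  - F4 is enolisable, so catalytic DBU in an EtOH–toluene slurry should interconvert the C2/C3 epimers. The centrosymmetric meso isomer is expected to be the higher-melting and less soluble one, as is usual for 2,3-disubstituted 1,4-diaryl-1,4-diketones, so it should crystallise and drain the equilibrium.
  - The route is rejoined at 12.

**Step 3.**
- What may go wrong:
  - The second enolisation may lag.
  - E/Z scrambling would multiply the diastereomers met in steps 4 and 5.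
  - The bis(enol ether) may hydrolyse on work-up.
  - Adventitious acid may trigger Paal–Knorr dehydration.
- Fallback: one ring at a time, so that no conjugated bis(enol ether) is ever made. It sets out from 4.
  - LiN(SiMe3)2 (1 equiv) and Me3SiCl in THF at −78 °C should give the Z mono(silyl enol ether) F5.
  - Et2Zn/CH2I2 should give the racemic keto siloxycyclopropane F6.
  - A second LiN(SiMe3)2/Me3SiCl treatment should give 7, now isolated, which takes up the second CH2 as in step 4.
  - The route is rejoined at 7.

Further compounds
F1 | step 6 | racemic 2-[4-(benzyloxy)benzyl]-1,4-bis[2,4-bis(benzyloxy)phenyl]butane-1,4-dione | O=C(c1ccc(OCc2ccccc2)cc1OCc1ccccc1)[C@H](Cc1ccc(OCc2ccccc2)cc1)CC(=O)c1ccc(OCc2ccccc2)cc1OCc1ccccc1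
F2 | step 4 | racemic (1R,1'R,2R,2'R)-2,2'-bis[2,4-bis(benzyloxy)phenyl]-2,2'-bis(trimethylsilyloxy)-1,1'-bi(cyclopropane) | C[Si](C)(C)O[C@]1(c2ccc(OCc3ccccc3)cc2OCc2ccccc2)C[C@@H]1[C@H]1C[C@]1(O[Si](C)(C)C)c1ccc(OCc2ccccc2)cc1OCc1ccccc1
F3 | step 4 | racemic (1R,1'R,2R,2'R)-2,2'-bis[2,4-bis(benzyloxy)phenyl]-[1,1'-bi(cyclopropane)]-2,2'-diol | O[C@]1(c2ccc(OCc3ccccc3)cc2OCc2ccccc2)C[C@@H]1[C@H]1C[C@]1(O)c1ccc(OCc2ccccc2)cc1OCc1ccccc1
F4 | step 4 | racemic (2R,3R)-2,3-bis[4-(benzyloxy)benzyl]-1,4-bis[2,4-bis(benzyloxy)phenyl]butane-1,4-dione | O=C(c1ccc(OCc2ccccc2)cc1OCc1ccccc1)[C@H](Cc1ccc(OCc2ccccc2)cc1)[C@@H](Cc1ccc(OCc2ccccc2)cc1)C(=O)c1ccc(OCc2ccccc2)cc1OCc1ccccc1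
F5 | step 3 | (Z)-1,4-bis[2,4-bis(benzyloxy)phenyl]-4-(trimethylsilyloxy)but-3-en-1-one | C[Si](C)(C)O/C(=C\CC(=O)c1ccc(OCc2ccccc2)cc1OCc1ccccc1)c1ccc(OCc2ccccc2)cc1OCc1ccccc1
F6 | step 3 | racemic 1-[2,4-bis(benzyloxy)phenyl]-2-{2-[2,4-bis(benzyloxy)phenyl]-2-(trimethylsilyloxy)cyclopropyl}ethanone, OSiMe3 cis to the CH2C(=O)Ar arm | C[Si](C)(C)O[C@]1(c2ccc(OCc3ccccc3)cc2OCc2ccccc2)C[C@@H]1CC(=O)c1ccc(OCc2ccccc2)cc1OCc1ccccc1
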